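# Bisoflavolin H: route design through anionic annulation of ring A of unit 2 onto a preformed pyranone

## The problem

Bisoflavolin H (21) consists of two isoflavones. Unit 1 is an 8-chloro-7-hydroxyisoflavone and unit 2 is genistein. The oxygen on C4' of unit 1 is bonded to C8 of unit 2, so ring B of unit 1 is a para-phenylene bridge held to unit 2 by a diaryl ether. The molecule has no stereocentre, so every difficulty is one of connectivity and regiochemistry. The hard bond is C8–O of unit 2. C8 lies between the C7 hydroxyl and the ring oxygen on C8a in an electron-rich phloroglucinol ring, so a late O-arylation there meets a doubly ortho-substituted centre. Any closure of ring C onto an aryloxyphloroglucinol must also choose between two ortho oxygens, that is between the 8-aryloxy and the 6-aryloxy chromone. In unit 1 the chlorine must end up on C8 between O1 and the C7 hydroxyl, and its presence rules out hydrogenolysis as a late deprotection. Both pyranone rings are opened by hydroxide and other hard nucleophiles at C2, and the free phloroglucinol ring of unit 2 is prone to oxidation and C-alkylation, so the four phenols are best released only at the end. A short solution is possible because ring A of unit 2 (C4a, C5, C6, C7, C8, C8a) is an acylphloroglucinol, a folded tetraketide, whose C8a oxygen is already O1 of the pyranone. If the pyranone exists first, C8 is only an aryloxymethyl carbon on pyranone C2 (acidified through the C2=C3 bond by the ring ketone and an ester on C3), C5 is that ester carbon, and C6 and C7 are an acetyl unit.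

## Retrosynthesis

**21 to 20.** Only O–CH3 bonds are cut. Methyl ethers are chosen for the three phenols of unit 2 because they survive alkylation, fluoride, oxidation and hot Lewis acid, and they are removed without hydrogen, which the C8 chlorine would not tolerate. The 7-hydroxyl of unit 1 needs no protection. The forward step must cleave three aryl methyl ethers and leave the diaryl ether alone.

**20 to 17 and 18.** Ring C of unit 1 is cut at C4–C4a, C2–C3 and O1–C2. This leads through deoxybenzoin 19 to arylacetic acid 17, 2-chlororesorcinol 18 and a one-carbon electrophile. Compared with a cross-coupling of a 3-halochromone, this cut needs no separate synthesis of a chlorinated chromone. Because C4 and C6 of 18 are equivalent, acylation can give only one ketone. Closure through the hydroxyl next to the ketone puts chlorine on C8 and leaves the 7-hydroxyl free. All of unit 2 is carried in 17, so the forward step must prefer the free resorcinol over the deactivated, chromone-bound rings.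

**17 to 14.** The carboxyl group of 17 is traced back to primary alcohol 16, its silyl ether 15 and diphenol 14. An arylacetic acid or ester could not pass through the anionic key step because its benzylic protons are acidic. The silylated 2-arylethanol is inert there and already has both carbons, so no homologation is needed later. The phenols of 14 are methylated before the oxidation, which a free phloroglucinol ring would not survive.

**14 to 11 and 12 (key disconnection).** Ring A of unit 2 is cut at C5–C6 and C7–C8, giving pyranone ester 11 and the acetyl donor 12, with methyl ketone 13 between them. The neighbouring cuts (O1–C8a or C4–C4a) are those of classical chromone syntheses and bring back the choice between two ortho oxygens. An O-arylation at C8 brings back the hindered coupling. Here O1 is on C8a before ring A exists and the aryloxy group is on the carbon that becomes C8, so neither question arises. Precursor 11 has no benzenoid ring A, only a trisubstituted 4-pyranone. The forward reaction must deprotonate the aryloxymethyl group, acylate it at carbon, and then close a six-membered ring by Claisen condensation onto the ester.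

**11 to 4 and 8.** The pyranone is cut at C3–C4 and O1–C6. β-Keto ester 4 supplies O1, C2 with its aryloxymethyl group, and C3 with its ester. Acid 8, as its chloride 9, supplies C4, C5 with the anisyl group, and C6 as a methoxymethylene carbon. The open tricarbonyl compound 10 closes by addition–elimination. Formylating a preformed triketone instead would leave a choice between two methylene groups. With the formyl carbon already in 8 the substitution pattern is unambiguous.

**4 to 2 and 3, and 2 to 1.** The ether oxygen that ends as the hindered C8–O bond is disconnected at O–CH2, giving phenol 2 and methyl 4-chloroacetoacetate 3. Phenol 2 is tyrosol 1 silylated at the aliphatic hydroxyl. This is the point of the plan: the most hindered bond of the target is made as an SN2 reaction of an unhindered phenoxide with a primary chloride.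

**8 to 5.** Acid 8 comes from ester 7, and 7 from methyl 4-methoxyphenylacetate 5 by formylation to 6 and O-methylation, the usual entry to β-methoxyacrylates.

## Roads not taken

**Alternative 1:** The bridging ring B of unit 1 is cut across C2'–C3' and C4'–C5' into methyl coumalate A1 and the aryl ethynyl ether A2.
- **Forward key step:** heated together, they should undergo a Diels–Alder addition, the terminal alkyne carbon bonding to C6 of A1 and the oxygen-bearing carbon to C3. Loss of CO2 then gives the para-aryloxybenzoate A3.
- **Merits:** this is a known reaction type for 2-pyranones and electron-rich alkynes, the regiochemistry is matched, no metal is needed, and the diaryl ether oxygen is never made by coupling at a hindered carbon.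
- **Weak points:** it builds the one ring that can simply be bought. A3 should also form in one step from methyl 4-fluorobenzoate A4 and phenol A5 by SNAr, whereas A2 must itself be made from A5 and is a heat-sensitive ynol ether. Beyond A3 the benzoate must be lengthened by one carbon to the arylacetic acid. Ring C of unit 2 must then be closed on the aryloxyphloroglucinol ring, where the acyl group has to enter between the benzyloxy and a methoxy group and not between the two methoxy groups. Only the benzyl ether marks the oxygen that is to become O1, and it must be removed by hydrogenolysis before the chlorine arrives.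
- **Comparison:** no step of Alternative 1 lies outside known chemistry, which is an advantage over the chosen plan. The chosen plan sets against this a shorter sequence and a C8 regiochemistry fixed by construction, not by selectivity.

**Alternative 2:** The O1–C8a bond of unit 1 is cut.
- **Forward key step:** the hydroxymethylene ketone A6, which carries a 3-chloro-2,4-difluorophenyl group, is treated with K2CO3 in DMF. Its enolate oxygen displaces the fluoride ortho to the carbonyl and closes ring C to give the 8-chloro-7-fluorochromone A7.
- **Merits:** SNAr closure of ortho-fluoroaryl ketone enolates is well precedented and runs under mild base. It would spare an advanced intermediate the hot Lewis acid of step 10, and the starting arene guarantees the position of the chlorine. For unit 1 it is as good as, or gentler than, the annulation used here.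
- **Weak points:** it solves the easier ring. The C7 fluorine of A7 must afterwards be exchanged for oxygen by a second SNAr on a chromone that hydroxide would open, which means an alkoxide and a further deprotection compatible with the aryl chloride. The fluorine para to the ketone in A6 is also activated and can be attacked by external nucleophiles during the closure. The benzyloxydimethoxyphenyl ether in A6 still has to become unit 2, with the same acylation and ring-closure regiochemistry left open as in Alternative 1.
- **Comparison:** the chosen plan answers with a one-pot annulation from 18 that delivers the free 7-hydroxyl directly, and it spends its one unprecedented step on the ring that causes the difficulty.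

**Alternative 3:** This plan also addresses unit 2, by cutting O1–C8a.
- **Forward key step:** oxidation of the 2,4,5-trimethoxyphenyl hydroxymethylene ketone A8 with (NH4)2Ce(NO3)6 (tetravalent cerium) in aqueous acetonitrile should give the acylquinone A9. Its enol oxygen adds to the quinone carbon next to the acyl group, and reduction with Na2S2O4 gives the 5,8-dihydroxy-7-methoxyisoflavone A10.
- **Merits:** the C8 oxygen is placed by construction, as in the chosen plan. In A10 the 5-hydroxyl is hydrogen-bonded to the carbonyl, so the 8-hydroxyl is the only phenol free to react. Each step has precedent in quinone chemistry.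
- **Weak points:** the C8–O–aryl bond must still be made by arylating the 8-hydroxyl of A10, a phenol flanked by a methoxy group and the ring oxygen, with an unactivated para-substituted arene. SNAr is not available, so a copper-mediated coupling is needed. Under the oxidative conditions of a boronic acid coupling with Cu(OAc)2 (divalent copper), hydroquinone A10 is liable to return to the quinone. The ceric oxidation must also spare the anisyl ring and the enol of A8.
- **Comparison:** Alternative 3 is safer up to A10 and weaker after it. The chosen plan makes the same ether bond as an SN2 reaction in step 2 and accepts an untested annulation in exchange.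

Key step: step 6

Remark: 21 has no stereocentre. Intermediates 10 and 13 each carry one enolisable CH and exist in the flask as metal enolates; they are drawn in the neutral keto form, and 6 is drawn as its enol.

## Route

Step 1
Reactants: 1 tyrosol [4-(2-hydroxyethyl)phenol]
Product: 2 4-[2-(tert-butyldimethylsilyloxy)ethyl]phenol
Conditions: TBSCl (1.05 equiv), imidazole, CH2Cl2/DMF, 0 °C
Reagents that add atoms: tert-butyldimethylsilyl chloride, CC(C)(C)[Si](C)(C)Cl
Why: Silyl ether formation; with imidazole as base the primary aliphatic hydroxyl is silylated faster than the un-ionised phenol, and any aryl silyl ether that forms can be cleaved selectively with K2CO3 in MeOH without touching the alkyl silyl ether.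

Step 2
Reactants: 2 4-[2-(tert-butyldimethylsilyloxy)ethyl]phenol; 3 methyl 4-chloroacetoacetate (methyl 4-chloro-3-oxobutanoate)
Product: 4 methyl 4-{4-[2-(tert-butyldimethylsilyloxy)ethyl]phenoxy}-3-oxobutanoate
Conditions: NaH (2.1 equiv), THF/DMF, 0 °C → rt; aq. NH4Cl
Reagents that add atoms: none
Why: Williamson-type SN2 displacement of the primary chloride by the sodium phenoxide; the second equivalent of NaH holds the β-keto ester as its enolate, which suppresses self-condensation and is the usual way aryloxy- and alkoxyacetoacetates are made from 4-chloroacetoacetates.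

Step 3
Reactants: 5 methyl 4-methoxyphenylacetate
Product: 7 methyl (E)-3-methoxy-2-(4-methoxyphenyl)acrylate, via hydroxymethylene ester 6 (not isolated)
Conditions: NaH, HCO2Me, THF, 0 °C → rt; then Me2SO4, DMF co-solvent, rt
Reagents that add atoms: methyl formate, COC=O; dimethyl sulfate, COS(=O)(=O)OC
Why: Crossed Claisen formylation of the arylacetate, then O-methylation of the sodium enolate of 6 by the hard electrophile Me2SO4, the standard entry to β-methoxyacrylates; the E isomer is thermodynamically preferred, and the alkene geometry is in any case erased in step 5.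

Step 4
Reactants: 7 methyl (E)-3-methoxy-2-(4-methoxyphenyl)acrylate
Product: 8 (E)-3-methoxy-2-(4-methoxyphenyl)acrylic acid
Conditions: LiOH·H2O, THF/MeOH/H2O, rt; then 1 M HCl to pH 3, 0 °C
Reagents that add atoms: lithium hydroxide, [Li+].[OH-]
Why: Saponification of the methyl ester; the β-methoxy enol ether is a vinylogous carbonate that hydroxide does not attack at room temperature and that survives a cold, brief acidification.

Step 5
Reactants: 8 (E)-3-methoxy-2-(4-methoxyphenyl)acrylic acid; 4 methyl 4-{4-[2-(tert-butyldimethylsilyloxy)ethyl]phenoxy}-3-oxobutanoate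
Product: 11 methyl 2-({4-[2-(tert-butyldimethylsilyloxy)ethyl]phenoxy}methyl)-5-(4-methoxyphenyl)-4-oxo-4H-pyran-3-carboxylate, via acid chloride 9 (not isolated), via tricarbonyl ester 10 (not isolated)
Conditions: (COCl)2, DMF (cat.), CH2Cl2, 0 °C → rt, evaporate; then 4, MgCl2, pyridine, CH2Cl2, 0 °C → rt; then DBU (0.2 equiv), rt
Reagents that add atoms: none
Why: Acid chloride formation, then C-acylation of the chelated magnesium enolate of β-keto ester 4 (soft enolisation, C-selective), then intramolecular oxa-Michael addition of the ketone enol oxygen of 10 to the β-methoxyenone with loss of methanol, the addition–elimination by which 4-pyranones and chromones are closed from β-alkoxyvinyl ketones. The substitution pattern of 11 is unambiguous because only the ketone enol of 10 can reach the methoxymethylene carbon through a six-membered transition state.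

Step 6
Reactants: 11 methyl 2-({4-[2-(tert-butyldimethylsilyloxy)ethyl]phenoxy}methyl)-5-(4-methoxyphenyl)-4-oxo-4H-pyran-3-carboxylate; 12 N-methoxy-N-methylacetamide
Product: 14 8-{4-[2-(tert-butyldimethylsilyloxy)ethyl]phenoxy}-5,7-dihydroxy-3-(4-methoxyphenyl)-4H-chromen-4-one, via methyl ketone 13 (not isolated)
Conditions: LiN(iPr)2 (1.1 equiv), THF, −78 °C; 12 (1.1 equiv), −78 → −20 °C; LiN(iPr)2 (2.5 equiv), −78 °C → rt; aq. NH4Cl
Reagents that add atoms: none
Why: Proposed new method: the methylene group of 11 is γ to both the ring ketone and the C3 ester through the C2=C3 bond, so LiN(iPr)2 at −78 °C should remove one of its protons in preference to adding at C6, as in the known lateral metalation and C-acylation of 2-alkyl-4-pyranones; the extended enolate attacks amide 12 at carbon through the usual chelated tetrahedral adduct, which collapses on warming because the ketone 13 so released is at once deprotonated to a doubly stabilised enolate. The second charge of base then removes a methyl proton of 13 (an acetoacetate-type dianion), and this terminal enolate attacks the neighbouring ester carbon in a 6-(enolendo)-exo-trig Claisen (Dieckmann-type) closure, methoxide leaves, and two enolisations give the aromatic 5,7-diol, isolated after protonation of its bis-phenoxide. The closest known reaction types are the Staunton–Weinreb annulation of toluate anions and the base-induced Claisen closure of 2-(2-oxopropyl)benzoates to naphthalene-1,3-diols; what is new is a pyranone ester as the ring that carries both reacting groups. No stereocentre is formed, and the one in 13 is lost on aromatisation. Three selectivities are needed: C- over O-acylation, secured by the Weinreb amide, which does not transfer acetyl irreversibly to oxygen; Claisen over aldol closure, secured because attack on the C4 carbonyl would build a bridged bicyclo[3.3.1] ring with a bridgehead alkene and because that carbonyl is a doubly vinylogous ester of low electrophilicity; and the position of the aryloxy group, which can only be C8 because O1 already sits on the future C8a. The negative charge carried by the pyranone throughout, and by the phloroglucinol ring at the end, also shields the unsubstituted C6 of 11 (C2 of 14) against addition of amide or methoxide.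

Step 7
Reactants: 14 8-{4-[2-(tert-butyldimethylsilyloxy)ethyl]phenoxy}-5,7-dihydroxy-3-(4-methoxyphenyl)-4H-chromen-4-one
Product: 15 8-{4-[2-(tert-butyldimethylsilyloxy)ethyl]phenoxy}-5,7-dimethoxy-3-(4-methoxyphenyl)-4H-chromen-4-one
Conditions: MeI (excess), K2CO3, DMF, 50 °C
Reagents that add atoms: iodomethane, CI
Why: Williamson O-methylation; the hydrogen-bonded 5-hydroxyl needs excess MeI and warming, which the silyl ether and the pyranone tolerate, and carbonate in DMF favours O- over C-methylation of the phloroglucinol ring.

Step 8
Reactants: 15 8-{4-[2-(tert-butyldimethylsilyloxy)ethyl]phenoxy}-5,7-dimethoxy-3-(4-methoxyphenyl)-4H-chromen-4-one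
Product: 16 8-[4-(2-hydroxyethyl)phenoxy]-5,7-dimethoxy-3-(4-methoxyphenyl)-4H-chromen-4-one
Conditions: Bu4NF, AcOH, THF, 0 °C → rt
Reagents that add atoms: none
Why: Fluoride-induced cleavage of the primary silyl ether; buffering with acetic acid keeps the medium from becoming basic enough to open the pyranone ring.

Step 9
Reactants: 16 8-[4-(2-hydroxyethyl)phenoxy]-5,7-dimethoxy-3-(4-methoxyphenyl)-4H-chromen-4-one
Product: 17 (4-{[5,7-dimethoxy-3-(4-methoxyphenyl)-4-oxo-4H-chromen-8-yl]oxy}phenyl)acetic acid
Conditions: TEMPO (cat.), PhI(OAc)2 (2.2 equiv), MeCN/H2O 1:1, rt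
Reagents that add atoms: water, O
Why: Oxoammonium-catalysed oxidation (TEMPO, trivalent iodine as terminal oxidant) of the primary alcohol through the aldehyde hydrate to the carboxylic acid; the reagent pair leaves aryl methyl ethers and the diaryl ether alone, and both phenols are masked.

Step 10
Reactants: 17 (4-{[5,7-dimethoxy-3-(4-methoxyphenyl)-4-oxo-4H-chromen-8-yl]oxy}phenyl)acetic acid; 18 2-chlororesorcinol (2-chlorobenzene-1,3-diol)
Product: 20 8-chloro-3-(4-{[5,7-dimethoxy-3-(4-methoxyphenyl)-4-oxo-4H-chromen-8-yl]oxy}phenyl)-7-hydroxy-4H-chromen-4-one, via deoxybenzoin 19 (not isolated)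
Conditions: 18 (2 equiv), BF3·OEt2, 85 °C; then DMF, MeSO2Cl, 60 °C; aq. NaOAc
Reagents that add atoms: N,N-dimethylformamide, CN(C)C=O
Why: Friedel–Crafts C-acylation of the resorcinol by the BF3-activated arylacetic acid at C4 (C4 and C6 of 18 are equivalent), then C-formylation of the activated methylene of the BF2-chelated deoxybenzoin 19 by the iminium salt from DMF and MeSO2Cl and closure through the hydroxyl ortho to the ketone with loss of dimethylamine, the standard one-pot deoxybenzoin-to-isoflavone sequence. That closure places the chlorine on C8 and leaves the other hydroxyl as the free 7-OH; partial loss of the chelated 5-methyl ether of unit 2 would be harmless, since step 11 removes it anyway.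

Step 11
Reactants: 20 8-chloro-3-(4-{[5,7-dimethoxy-3-(4-methoxyphenyl)-4-oxo-4H-chromen-8-yl]oxy}phenyl)-7-hydroxy-4H-chromen-4-one
Product: 21 bisoflavolin H, 8-chloro-3-(4-{[5,7-dihydroxy-3-(4-hydroxyphenyl)-4-oxo-4H-chromen-8-yl]oxy}phenyl)-7-hydroxy-4H-chromen-4-one
Conditions: BBr3 (excess), CH2Cl2, −78 °C → rt; then MeOH/H2O
Reagents that add atoms: none
Why: Lewis acid cleavage of the three aryl methyl ethers by BBr3 (bromide attack at methyl); diaryl ethers, the aryl chloride and the pyranone rings are inert to it, so the bridging ether survives while all four phenols are released.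

## Compound list

1 | tyrosol, 4-(2-hydroxyethyl)phenol | OCCc1ccc(O)cc1 | starting material
2 | 4-[2-(tert-butyldimethylsilyloxy)ethyl]phenol | CC(C)(C)[Si](C)(C)OCCc1ccc(O)cc1 | intermediate
3 | methyl 4-chloroacetoacetate (methyl 4-chloro-3-oxobutanoate) | COC(=O)CC(=O)CCl | starting material
4 | methyl 4-{4-[2-(tert-butyldimethylsilyloxy)ethyl]phenoxy}-3-oxobutanoate | COC(=O)CC(=O)COc1ccc(CCO[Si](C)(C)C(C)(C)C)cc1 | intermediate
5 | methyl 4-methoxyphenylacetate | COc1ccc(CC(=O)OC)cc1 | starting material
6 | methyl 3-hydroxy-2-(4-methoxyphenyl)acrylate (sodium enolate in the flask, not isolated) | COC(=O)C(=CO)c1ccc(OC)cc1 | intermediate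
7 | methyl (E)-3-methoxy-2-(4-methoxyphenyl)acrylate | CO/C=C(\c1ccc(OC)cc1)C(=O)OC | intermediate
8 | (E)-3-methoxy-2-(4-methoxyphenyl)acrylic acid | CO/C=C(\c1ccc(OC)cc1)C(=O)O | intermediate
9 | (E)-3-methoxy-2-(4-methoxyphenyl)acryloyl chloride (not isolated) | CO/C=C(\c1ccc(OC)cc1)C(=O)Cl | intermediate
10 | methyl 4-{4-[2-(tert-butyldimethylsilyloxy)ethyl]phenoxy}-2-[(E)-3-methoxy-2-(4-methoxyphenyl)acryloyl]-3-oxobutanoate (magnesium chelate in the flask, not isolated) | COC(=O)C(C(=O)COc1ccc(CCO[Si](C)(C)C(C)(C)C)cc1)C(=O)/C(=C/OC)c1ccc(OC)cc1 | intermediate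
11 | methyl 2-({4-[2-(tert-butyldimethylsilyloxy)ethyl]phenoxy}methyl)-5-(4-methoxyphenyl)-4-oxo-4H-pyran-3-carboxylate | COC(=O)c1c(COc2ccc(CCO[Si](C)(C)C(C)(C)C)cc2)occ(-c2ccc(OC)cc2)c1=O | intermediate
12 | N-methoxy-N-methylacetamide | CC(=O)N(C)OC | starting material
13 | methyl 2-(1-{4-[2-(tert-butyldimethylsilyloxy)ethyl]phenoxy}-2-oxopropyl)-5-(4-methoxyphenyl)-4-oxo-4H-pyran-3-carboxylate (lithium enolate in the flask, not isolated) | COC(=O)c1c(C(Oc2ccc(CCO[Si](C)(C)C(C)(C)C)cc2)C(C)=O)occ(-c2ccc(OC)cc2)c1=O | intermediate
14 | 8-{4-[2-(tert-butyldimethylsilyloxy)ethyl]phenoxy}-5,7-dihydroxy-3-(4-methoxyphenyl)-4H-chromen-4-one | COc1ccc(cc1)-c1coc2c(Oc3ccc(CCO[Si](C)(C)C(C)(C)C)cc3)c(O)cc(O)c2c1=O | intermediate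
15 | 8-{4-[2-(tert-butyldimethylsilyloxy)ethyl]phenoxy}-5,7-dimethoxy-3-(4-methoxyphenyl)-4H-chromen-4-one | COc1ccc(cc1)-c1coc2c(Oc3ccc(CCO[Si](C)(C)C(C)(C)C)cc3)c(OC)cc(OC)c2c1=O | intermediate
16 | 8-[4-(2-hydroxyethyl)phenoxy]-5,7-dimethoxy-3-(4-methoxyphenyl)-4H-chromen-4-one | COc1ccc(cc1)-c1coc2c(Oc3ccc(CCO)cc3)c(OC)cc(OC)c2c1=O | intermediate
17 | (4-{[5,7-dimethoxy-3-(4-methoxyphenyl)-4-oxo-4H-chromen-8-yl]oxy}phenyl)acetic acid | COc1ccc(cc1)-c1coc2c(Oc3ccc(CC(=O)O)cc3)c(OC)cc(OC)c2c1=O | intermediate
18 | 2-chlororesorcinol (2-chlorobenzene-1,3-diol) | Oc1cccc(O)c1Cl | starting material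
19 | 1-(3-chloro-2,4-dihydroxyphenyl)-2-(4-{[5,7-dimethoxy-3-(4-methoxyphenyl)-4-oxo-4H-chromen-8-yl]oxy}phenyl)ethan-1-one (BF2 chelate in the flask, not isolated) | COc1ccc(cc1)-c1coc2c(Oc3ccc(CC(=O)c4ccc(O)c(Cl)c4O)cc3)c(OC)cc(OC)c2c1=O | intermediate
20 | 8-chloro-3-(4-{[5,7-dimethoxy-3-(4-methoxyphenyl)-4-oxo-4H-chromen-8-yl]oxy}phenyl)-7-hydroxy-4H-chromen-4-one | COc1ccc(cc1)-c1coc2c(Oc3ccc(cc3)-c3coc4c(Cl)c(O)ccc4c3=O)c(OC)cc(OC)c2c1=O | intermediate
21 | bisoflavolin H, 8-chloro-3-(4-{[5,7-dihydroxy-3-(4-hydroxyphenyl)-4-oxo-4H-chromen-8-yl]oxy}phenyl)-7-hydroxy-4H-chromen-4-one | O=c1c(-c2ccc(Oc3c(O)cc(O)c4c(=O)c(-c5ccc(O)cc5)coc34)cc2)coc2c(Cl)c(O)ccc12 | target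

## Step count and least certain steps

Total: 11 steps. Longest linear sequence: 9 steps (steps 3, 4, 5, 6, 7, 8, 9, 10, 11 from 5; equally steps 1, 2, 5 to 11 from 1).

**Step 6 (key step, proposed new method).** Three processes may defeat it:
- conjugate addition of the amide base to the unsubstituted C6 of the pyranone, with ring opening, in competition with lateral deprotonation;
- failure of the tetrahedral adduct to collapse before the second charge of base, so that no methyl ketone is present to be deprotonated;
- stalling of the Claisen closure, because the first enolate is delocalised into the ester that has to be attacked and lowers its electrophilicity.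

The fallback uses only known reaction types and sets out from 2. Commercial 5,7-dimethoxy-3-(4-methoxyphenyl)-4H-chromen-4-one F1 is brominated with N-bromosuccinimide, which for 5,7-dialkoxychromones is expected to go to C8, to give 8-bromo-5,7-dimethoxy-3-(4-methoxyphenyl)-4H-chromen-4-one F2. Ullmann ether coupling of F2 with phenol 2 (CuI, picolinic acid, K3PO4, DMSO, 100 °C) should give 15, where the route is rejoined. This gives up the main advantage of the plan, since the hindered C8–O bond is then made by coupling.

**Step 5.** The enolate carbon of 4 may attack the methoxymethylene carbon of 9 by addition–elimination instead of the acyl chloride, which after lactonisation would lead into the 2-pyranone series. O-acylation and sluggish closure of 10 are lesser risks. The fallback sets out from 4 and removes the ambident electrophile. Under the same MgCl2/pyridine conditions, 4 is acylated with commercial (4-methoxyphenyl)acetyl chloride to give methyl 4-{4-[2-(tert-butyldimethylsilyloxy)ethyl]phenoxy}-2-[(4-methoxyphenyl)acetyl]-3-oxobutanoate F3. Heating F3 with N,N-dimethylformamide dimethyl acetal in toluene should aminomethylenate the more acidic benzylic methylene and close the ring with loss of dimethylamine, giving 11. The price is a selectivity between two methylene groups that the main route does not need.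

**Step 10.** The Friedel–Crafts acylation may be slow or misdirected, through poor solubility of 17 in BF3·OEt2 or acylation of the electron-rich rings of 17 itself, leading to oligomers. The fallback sets out from 17 and separates acylation, deprotection and annulation.
- Acid 17 is converted with oxalyl chloride into (4-{[5,7-dimethoxy-3-(4-methoxyphenyl)-4-oxo-4H-chromen-8-yl]oxy}phenyl)acetyl chloride F4.
- F4 acylates commercial 2-chloro-1,3-dimethoxybenzene (AlCl3, CH2Cl2, 0 °C) at C4 to give 1-(3-chloro-2,4-dimethoxyphenyl)-2-(4-{[5,7-dimethoxy-3-(4-methoxyphenyl)-4-oxo-4H-chromen-8-yl]oxy}phenyl)ethan-1-one F5. Any concomitant loss of chelated methyl ethers is of no consequence.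
- BBr3 then removes all five methyl groups to give 1-(3-chloro-2,4-dihydroxyphenyl)-2-(4-{[5,7-dihydroxy-3-(4-hydroxyphenyl)-4-oxo-4H-chromen-8-yl]oxy}phenyl)ethan-1-one F6.
- The BF3·OEt2/DMF/MeSO2Cl ring closure, which tolerates free phenols, converts F6 into 21, where the route ends.

**Step 2.** Self-condensation of the chloro keto ester enolate, or C- instead of O-alkylation, may erode the alkylation. The fallback sets out from 2 and builds the keto ester by chain extension.
- Alkylation of 2 with methyl bromoacetate (K2CO3, acetone) gives methyl {4-[2-(tert-butyldimethylsilyloxy)ethyl]phenoxy}acetate F7.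
- LiOH hydrolysis gives {4-[2-(tert-butyldimethylsilyloxy)ethyl]phenoxy}acetic acid F8.
- 1,1'-Carbonyldiimidazole converts F8 into 1-({4-[2-(tert-butyldimethylsilyloxy)ethyl]phenoxy}acetyl)-1H-imidazole F9.
- F9 is acylated onto the magnesium salt of monomethyl malonate (KO2CCH2CO2Me, MgCl2) with decarboxylation to give 4.

## Further compounds

F1 | step 6 | 5,7-dimethoxy-3-(4-methoxyphenyl)-4H-chromen-4-one | COc1ccc(cc1)-c1coc2cc(OC)cc(OC)c2c1=O
F2 | step 6 | 8-bromo-5,7-dimethoxy-3-(4-methoxyphenyl)-4H-chromen-4-one | COc1ccc(cc1)-c1coc2c(Br)c(OC)cc(OC)c2c1=O
F3 | step 5 | methyl 4-{4-[2-(tert-butyldimethylsilyloxy)ethyl]phenoxy}-2-[(4-methoxyphenyl)acetyl]-3-oxobutanoate | COC(=O)C(C(=O)COc1ccc(CCO[Si](C)(C)C(C)(C)C)cc1)C(=O)Cc1ccc(OC)cc1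
F4 | step 10 | (4-{[5,7-dimethoxy-3-(4-methoxyphenyl)-4-oxo-4H-chromen-8-yl]oxy}phenyl)acetyl chloride | COc1ccc(cc1)-c1coc2c(Oc3ccc(CC(=O)Cl)cc3)c(OC)cc(OC)c2c1=O
F5 | step 10 | 1-(3-chloro-2,4-dimethoxyphenyl)-2-(4-{[5,7-dimethoxy-3-(4-methoxyphenyl)-4-oxo-4H-chromen-8-yl]oxy}phenyl)ethan-1-one | COc1ccc(cc1)-c1coc2c(Oc3ccc(CC(=O)c4ccc(OC)c(Cl)c4OC)cc3)c(OC)cc(OC)c2c1=O
F6 | step 10 | 1-(3-chloro-2,4-dihydroxyphenyl)-2-(4-{[5,7-dihydroxy-3-(4-hydroxyphenyl)-4-oxo-4H-chromen-8-yl]oxy}phenyl)ethan-1-one | O=C(Cc1ccc(Oc2c(O)cc(O)c3c(=O)c(-c4ccc(O)cc4)coc23)cc1)c1ccc(O)c(Cl)c1O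
F7 | step 2 | methyl {4-[2-(tert-butyldimethylsilyloxy)ethyl]phenoxy}acetate | COC(=O)COc1ccc(CCO[Si](C)(C)C(C)(C)C)cc1
F8 | step 2 | {4-[2-(tert-butyldimethylsilyloxy)ethyl]phenoxy}acetic acid | OC(=O)COc1ccc(CCO[Si](C)(C)C(C)(C)C)cc1
F9 | step 2 | 1-({4-[2-(tert-butyldimethylsilyloxy)ethyl]phenoxy}acetyl)-1H-imidazole | O=C(COc1ccc(CCO[Si](C)(C)C(C)(C)C)cc1)n1ccnc1
A1 | alternative 1 | methyl coumalate (methyl 2-oxo-2H-pyran-5-carboxylate) | COC(=O)c1ccc(=O)oc1
A2 | alternative 1 | 1-(benzyloxy)-2-(ethynyloxy)-3,5-dimethoxybenzene | C#COc1c(OCc2ccccc2)cc(OC)cc1OC
A3 | alternative 1 | methyl 4-[2-(benzyloxy)-4,6-dimethoxyphenoxy]benzoate | COC(=O)c1ccc(Oc2c(OCc3ccccc3)cc(OC)cc2OC)cc1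
A4 | alternative 1 | methyl 4-fluorobenzoate | COC(=O)c1ccc(F)cc1
A5 | alternative 1 | 2-(benzyloxy)-4,6-dimethoxyphenol | Oc1c(OCc2ccccc2)cc(OC)cc1OC
A6 | alternative 2 | 2-{4-[2-(benzyloxy)-4,6-dimethoxyphenoxy]phenyl}-1-(3-chloro-2,4-difluorophenyl)-3-hydroxyprop-2-en-1-one | O=C(C(=CO)c1ccc(Oc2c(OCc3ccccc3)cc(OC)cc2OC)cc1)c1ccc(F)c(Cl)c1F
A7 | alternative 2 | 3-{4-[2-(benzyloxy)-4,6-dimethoxyphenoxy]phenyl}-8-chloro-7-fluoro-4H-chromen-4-one | O=c1c(-c2ccc(Oc3c(OCc4ccccc4)cc(OC)cc3OC)cc2)coc2c(Cl)c(F)ccc12
A8 | alternative 3 | 3-hydroxy-2-(4-methoxyphenyl)-1-(2,4,5-trimethoxyphenyl)prop-2-en-1-one | COc1ccc(cc1)C(=CO)C(=O)c1cc(OC)c(OC)cc1OC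
A9 | alternative 3 | 2-[3-hydroxy-2-(4-methoxyphenyl)acryloyl]-5-methoxy-1,4-benzoquinone | COC1=CC(=O)C(=CC1=O)C(=O)C(=CO)c1ccc(OC)cc1
A10 | alternative 3 | 5,8-dihydroxy-7-methoxy-3-(4-methoxyphenyl)-4H-chromen-4-one | COc1cc(O)c2c(=O)c(-c3ccc(OC)cc3)coc2c1O
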